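**Plan**
Numbering: lactone ring O1, C2 (C=O), C3, C4 (OAc), C5; side chain C1' (=CH on C3) to C10' (CH2OBz).
Cuts: (a) O1–C5. This bond is allylic to the 2-methylprop-1-enyl group on C5, so it corresponds to capture of a dimethylallyl cation by the C2 carboxyl group of an open-chain acid that carries a tertiary allylic alcohol. (b) C2'–C3', by a vinylogous Mukaiyama aldol. (c) C3–C4, by a deconjugative Evans aldol.
Forward: a crotonoyl imide and a C5 γ-silyloxy enal are joined at C3–C4. The derived silyl dienolate and a nerol-derived enal are joined at C2'–C3', which also creates C3=C1'. Desilylation and double acetylation follow, and the only ring closes last.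
Stereochemistry: C4 comes from the oxazolidinone auxiliary, C3' from a chiral Lewis-base catalyst, and C5 from C4 during ring closure. 8'Z comes with nerol, 4'E from the Riley oxidation, and C3=C1' E from the s-trans dienolate.
The tertiary carbinol is carried from the start as a silyl ether, so no late oxidation has to choose among four alkenes.

Key step: step 15

Assumption: the (R,R) enantiomer of the bis-phosphoramide catalyst is taken to direct addition to the Re face of the nerol-derived enal, the face that gives 3'R; if its sense proves opposite, the (S,S) enantiomer is used.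

Step 1
Reactants: 1 nerol
Product: 2 neryl benzoate [(2Z)-3,7-dimethylocta-2,6-dien-1-yl benzoate]
Conditions: BzCl, pyridine, CH2Cl2, 0 °C to rt
Reagents that add atoms: benzoyl chloride, O=C(Cl)c1ccccc1
Why: O-Acylation of a primary allylic alcohol with an acid chloride is routine, and installing the benzoate of the target now also lowers the electron density of the neighbouring Z alkene for the next step.

Step 2
Reactants: 2 neryl benzoate
Product: 3 (2Z,6E)-8-hydroxy-3,7-dimethylocta-2,6-dien-1-yl benzoate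
Conditions: SeO2 (10 mol %), t-BuOOH, salicylic acid (10 mol %), CH2Cl2, 0 °C to rt
Reagents that add atoms: tert-butyl hydroperoxide, CC(C)(C)OO (terminal source of the new oxygen atom); SeO2, O=[Se]=O (relays it)
Why: The Riley allylic oxidation (ene reaction, then [2,3]-sigmatropic shift) picks the more electron-rich terminal alkene and, as is general for a gem-dimethyl terminus, the methyl group trans to the chain, which fixes the 6E geometry; any aldehyde formed by over-oxidation is carried into step 3.

Step 3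
Reactants: 3 (2Z,6E)-8-hydroxy-3,7-dimethylocta-2,6-dien-1-yl benzoate
Product: 4 (2Z,6E)-3,7-dimethyl-8-oxoocta-2,6-dien-1-yl benzoate
Conditions: MnO2 (activated, excess), CH2Cl2, rt
Reagents that add atoms: none
Why: MnO2 oxidation is selective for allylic alcohols and should give the enal without touching the benzoate or scrambling either alkene.

Step 4
Reactants: 5 2-methylbut-3-en-2-ol; 6 (E)-but-2-enal
Product: 7 (E)-4-hydroxy-4-methylpent-2-enal
Conditions: second-generation Hoveyda–Grubbs catalyst RuCl2(H2IMes)(=CH-C6H4-2-OiPr) (3 mol %), excess 6, CH2Cl2, 40 °C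
Reagents that add atoms: none
Why: Olefin cross-metathesis of a free tertiary allylic alcohol with an enal joins two partners that homodimerise only slowly, loss of propene drives the exchange, and the conjugated alkene forms under thermodynamic control as the E isomer.

Step 5
Reactants: 7 (E)-4-hydroxy-4-methylpent-2-enal
Product: 8 (E)-4-methyl-4-(triethylsilyloxy)pent-2-enal
Conditions: Et3SiOTf, 2,6-lutidine, CH2Cl2, −78 to 0 °C
Reagents that add atoms: triethylsilyl triflate, CC[Si](CC)(CC)OS(=O)(=O)C(F)(F)F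
Why: A silyl triflate with a hindered pyridine base silylates tertiary alcohols readily, and the enal cannot enolise because its γ-carbon is quaternary.

Step 6
Reactants: 9 (S)-4-benzyl-1,3-oxazolidin-2-one; 10 (E)-but-2-enoyl chloride
Product: 12 (S)-4-benzyl-3-[(E)-but-2-enoyl]-1,3-oxazolidin-2-one, via lithium oxazolidinide 11 (not isolated)
Conditions: n-BuLi, THF, −78 °C; then 10, −78 to 0 °C
Reagents that add atoms: n-butyllithium, [Li]CCCC (lithium only in 11)
Why: N-Acylation of the lithiated oxazolidinone with an acid chloride is the standard entry to enoyl imides and leaves the E alkene and the auxiliary stereocentre untouched.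

Step 7
Reactants: 12 (S)-4-benzyl-3-[(E)-but-2-enoyl]-1,3-oxazolidin-2-one; 8 (E)-4-methyl-4-(triethylsilyloxy)pent-2-enal
Product: 15 (S)-4-benzyl-3-[(2S,3R,4E)-2-ethenyl-3-hydroxy-6-methyl-6-(triethylsilyloxy)hept-4-enoyl]-1,3-oxazolidin-2-one, via boron dienolate 13 (not isolated), via boron aldolate 14 (not isolated)
Conditions: Bu2BOTf, Et3N, CH2Cl2, −78 to 0 °C; 8, −78 to 0 °C; then H2O2, MeOH, pH 7 buffer, 0 °C
Reagents that add atoms: dibutylboron triflate, CCCCB(CCCC)OS(=O)(=O)C(F)(F)F (boron and butyl groups only in 13 and 14)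
Why: In the deconjugative Evans syn aldol reaction Bu2BOTf/Et3N removes a γ-proton to give the Z boron dienolate 13, which adds through its α-carbon to the aldehyde in a chair-like cyclic transition state on the face remote from the benzyl group, setting 3R (C4 of the lactone) together with a 2S centre that is erased later.

Step 8
Reactants: 15 aldol adduct
Product: 16 (S)-4-benzyl-3-[(2S,3R,4E)-3-(tert-butyldimethylsilyloxy)-2-ethenyl-6-methyl-6-(triethylsilyloxy)hept-4-enoyl]-1,3-oxazolidin-2-one
Conditions: t-BuMe2SiOTf, 2,6-lutidine, CH2Cl2, 0 °C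
Reagents that add atoms: tert-butyldimethylsilyl triflate, CC(C)(C)[Si](C)(C)OS(=O)(=O)C(F)(F)F
Why: Silylation of the secondary alcohol under non-basic conditions blocks retro-aldol cleavage and places a poor leaving group β to the carbonyl group for the enolate chemistry ahead.

Step 9
Reactants: 16 silylated imide
Product: 18 (2S,3R,4E)-3-(tert-butyldimethylsilyloxy)-2-ethenyl-6-methyl-6-(triethylsilyloxy)hept-4-enoic acid, via peroxy acid 17 (not isolated)
Conditions: LiOH, H2O2, THF/H2O, 0 °C; aq. Na2SO3; HCl to pH 4 at 0 °C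
Reagents that add atoms: hydrogen peroxide, OO
Why: Hydroperoxide-mediated imide cleavage attacks the exocyclic carbonyl group selectively and is too weakly basic to enolise the α-vinyl imide, so the silyloxy group should not be eliminated and the auxiliary is recovered.

Step 10
Reactants: 18 acid
Product: 19 2-(trimethylsilyl)ethyl (2S,3R,4E)-3-(tert-butyldimethylsilyloxy)-2-ethenyl-6-methyl-6-(triethylsilyloxy)hept-4-enoate
Conditions: Me3SiCH2CH2OH, PPh3, DIAD, THF, 0 °C to rt
Reagents that add atoms: 2-(trimethylsilyl)ethanol, C[Si](C)(C)CCO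
Why: The Mitsunobu esterification activates the primary alcohol and not the acid, so the α-vinyl acid is esterified without acyl activation and hence without alkene migration, and this ester is chosen because fluoride will later remove it together with the silyl ethers.

Step 11
Reactants: 19 silylethyl ester
Product: 21 (3R,4E)-1,3-bis(tert-butyldimethylsilyloxy)-2-ethenyl-6-methyl-6-(triethylsilyloxy)-1-[2-(trimethylsilyl)ethoxy]hepta-1,4-diene (ketene acetal geometry left open because it is lost in step 12), via lithium dienolate 20 (not isolated)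
Conditions: LiN(iPr)2 (commercial solution), THF, −78 °C; t-BuMe2SiCl, DMPU, −78 to −20 °C; non-aqueous work-up
Reagents that add atoms: tert-butyldimethylsilyl chloride, CC(C)(C)[Si](C)(C)Cl; lithium diisopropylamide, [Li]N(C(C)C)C(C)C (lithium only in 20)
Why: Kinetic removal of the doubly activated α-hydrogen and O-silylation of the lithium dienolate is the standard preparation of 1-alkoxy-1-silyloxy-1,3-dienes, silyloxide is a poor enough leaving group to stay in place at low temperature, and only C2 becomes planar while C3 is untouched.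

Step 12
Reactants: 21 silyl dienolate; 4 (2Z,6E)-3,7-dimethyl-8-oxoocta-2,6-dien-1-yl benzoate
Product: 23 2-(trimethylsilyl)ethyl (2E,3R,4E)-2-[(3R,4E,8Z)-10-(benzoyloxy)-3-hydroxy-4,8-dimethyldeca-4,8-dien-1-ylidene]-3-(tert-butyldimethylsilyloxy)-6-methyl-6-(triethylsilyloxy)hept-4-enoate, via trichlorosilyl ether 22 (not isolated)
Conditions: SiCl4 (1.1 equiv), (R,R)-bis-phosphoramide (pentamethylene-linked dimer of the N,N'-dimethyl-1,1'-binaphthyl-2,2'-diamine phosphoramide, 5 mol %), iPr2NEt (10 mol %), CH2Cl2, −78 °C; aq. NaHCO3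
Reagents that add atoms: silicon tetrachloride, Cl[Si](Cl)(Cl)Cl (silicon and chlorine only in 22)
Why: In this catalytic enantioselective vinylogous Mukaiyama aldol reaction the phosphoramide-bound trichlorosilyl cation activates the conjugated aldehyde, the dienolate, whose α-carbon is fully blocked, attacks through its terminal CH2 group on the Re face under catalyst control to set 3'R, and reaction through the s-trans diene places the new chain trans to the ester (2E).

Step 13
Reactants: 23 vinylogous aldol product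
Product: 24 (2E,3R,4E)-2-[(3R,4E,8Z)-10-(benzoyloxy)-3-hydroxy-4,8-dimethyldeca-4,8-dien-1-ylidene]-3,6-dihydroxy-6-methylhept-4-enoic acid
Conditions: Bu4NF (5 equiv), THF, 0 °C to rt; HCl to pH 4 at 0 °C
Reagents that add atoms: none
Why: Fluoride cleaves both silyl ethers and fragments the 2-(trimethylsilyl)ethyl ester in one operation while the benzoate and both stereocentres are left alone, and freeing the acid before the acetates are in place avoids exposing allylic acetates next to an acidic γ-CH2 group to basic fluoride.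

Step 14
Reactants: 24 trihydroxy acid
Product: 26 (2E,3R,4E)-3-acetoxy-2-[(3R,4E,8Z)-3-acetoxy-10-(benzoyloxy)-4,8-dimethyldeca-4,8-dien-1-ylidene]-6-hydroxy-6-methylhept-4-enoic acid, via mixed anhydride 25 (not isolated)
Conditions: Ac2O, pyridine, DMAP (5 mol %), CH2Cl2, 0 °C; then H2O, THF, rt
Reagents that add atoms: acetic anhydride, CC(=O)OC(C)=O
Why: Pyridine/DMAP-catalysed acetylation is much faster at the two secondary alcohols than at the tertiary one, and the mixed anhydride formed at the carboxyl group is hydrolysed selectively by water.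

Step 15
Reactants: 26 diacetoxy hydroxy acid
Product: 28 (3E,4S,5R)-4-acetoxy-3-[(3R,4E,8Z)-3-acetoxy-10-(benzoyloxy)-4,8-dimethyldeca-4,8-dien-1-ylidene]-5-(2-methylprop-1-en-1-yl)oxolan-2-one, via allyl cation 27 (not isolated)
Conditions: camphor-10-sulfonic acid (10 mol %), 4 Å molecular sieves, CH2Cl2, 0 °C to rt
Reagents that add atoms: none
Why: The sulfonic acid protonates the tertiary allylic hydroxyl group, water departs, and the carboxyl oxygen captures cation 27 at its secondary terminus, so that O1–C5 forms while the C=C bond moves outwards to give the 2-methylprop-1-enyl group, and proton loss then releases 28. The closest known reaction type is the acid-catalysed dehydrative cyclisation of tertiary allylic alcohols onto internal carboxyl or hydroxyl groups with allylic transposition (an SN1'-type lactonisation). The ring O1–C2–C3–C4–C5 closes in the 5-exo-trig mode, whereas attack at the tertiary terminus would need a seven-membered ring holding an E alkene and is excluded. C5 is controlled by the C4 stereocentre, because closure should run through the rotamer that turns the C4–H bond towards the allyl unit and the acetoxy group outwards, and the same trans (4S,5R) result follows if the C4 acetate first bridges to C5 as an acetoxonium ion that the carboxyl group opens with inversion. The step needs chemoselective ionisation, which the substrate secures because the tertiary allylic alcohol ionises far more easily than the secondary allylic acetate or the primary allylic benzoate under a catalytic amount of a moderately strong acid. The sieves bind the released water so that it cannot open the acetoxonium ion.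

**Compound list**
1 | nerol, (2Z)-3,7-dimethylocta-2,6-dien-1-ol | CC(C)=CCC/C(C)=C\CO | starting material
2 | neryl benzoate | CC(C)=CCC/C(C)=C\COC(=O)c1ccccc1 | intermediate
3 | (2Z,6E)-8-hydroxy-3,7-dimethylocta-2,6-dien-1-yl benzoate | OC/C(C)=C/CC/C(C)=C\COC(=O)c1ccccc1 | intermediate
4 | (2Z,6E)-3,7-dimethyl-8-oxoocta-2,6-dien-1-yl benzoate | O=C/C(C)=C/CC/C(C)=C\COC(=O)c1ccccc1 | intermediate
5 | 2-methylbut-3-en-2-ol | C=CC(C)(C)O | starting material
6 | (E)-but-2-enal | C/C=C/C=O | starting material
7 | (E)-4-hydroxy-4-methylpent-2-enal | CC(C)(O)/C=C/C=O | intermediate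
8 | (E)-4-methyl-4-(triethylsilyloxy)pent-2-enal | CC[Si](CC)(CC)OC(C)(C)/C=C/C=O | intermediate
9 | (S)-4-benzyl-1,3-oxazolidin-2-one | O=C1N[C@@H](Cc2ccccc2)CO1 | starting material
10 | (E)-but-2-enoyl chloride | C/C=C/C(=O)Cl | starting material
11 | N-lithio-(S)-4-benzyl-1,3-oxazolidin-2-one | [Li]N1[C@@H](Cc2ccccc2)COC1=O | intermediate
12 | (S)-4-benzyl-3-[(E)-but-2-enoyl]-1,3-oxazolidin-2-one | C/C=C/C(=O)N1[C@@H](Cc2ccccc2)COC1=O | intermediate
13 | (Z)-O-dibutylboryl dienolate of 12 | C=C/C=C(\OB(CCCC)CCCC)N1[C@@H](Cc2ccccc2)COC1=O | intermediate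
14 | O-dibutylboryl aldolate of 15 | O=C(N1[C@@H](Cc2ccccc2)COC1=O)[C@@H](C=C)[C@H](OB(CCCC)CCCC)/C=C/C(C)(C)O[Si](CC)(CC)CC | intermediate
15 | (S)-4-benzyl-3-[(2S,3R,4E)-2-ethenyl-3-hydroxy-6-methyl-6-(triethylsilyloxy)hept-4-enoyl]-1,3-oxazolidin-2-one | O=C(N1[C@@H](Cc2ccccc2)COC1=O)[C@@H](C=C)[C@H](O)/C=C/C(C)(C)O[Si](CC)(CC)CC | intermediate
16 | 3-O-tert-butyldimethylsilyl ether of 15 | O=C(N1[C@@H](Cc2ccccc2)COC1=O)[C@@H](C=C)[C@H](O[Si](C)(C)C(C)(C)C)/C=C/C(C)(C)O[Si](CC)(CC)CC | intermediate
17 | peroxy acid corresponding to 18 | OOC(=O)[C@@H](C=C)[C@H](O[Si](C)(C)C(C)(C)C)/C=C/C(C)(C)O[Si](CC)(CC)CC | intermediate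
18 | (2S,3R,4E)-3-(tert-butyldimethylsilyloxy)-2-ethenyl-6-methyl-6-(triethylsilyloxy)hept-4-enoic acid | OC(=O)[C@@H](C=C)[C@H](O[Si](C)(C)C(C)(C)C)/C=C/C(C)(C)O[Si](CC)(CC)CC | intermediate
19 | 2-(trimethylsilyl)ethyl ester of 18 | C[Si](C)(C)CCOC(=O)[C@@H](C=C)[C@H](O[Si](C)(C)C(C)(C)C)/C=C/C(C)(C)O[Si](CC)(CC)CC | intermediate
20 | lithium dienolate of 19 | [Li]OC(OCC[Si](C)(C)C)=C(C=C)[C@H](O[Si](C)(C)C(C)(C)C)/C=C/C(C)(C)O[Si](CC)(CC)CC | intermediate
21 | (3R,4E)-1,3-bis(tert-butyldimethylsilyloxy)-2-ethenyl-6-methyl-6-(triethylsilyloxy)-1-[2-(trimethylsilyl)ethoxy]hepta-1,4-diene | CC(C)(C)[Si](C)(C)OC(OCC[Si](C)(C)C)=C(C=C)[C@H](O[Si](C)(C)C(C)(C)C)/C=C/C(C)(C)O[Si](CC)(CC)CC | intermediate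
22 | 3'-O-trichlorosilyl ether of 23 | Cl[Si](Cl)(Cl)O[C@H](C/C=C(/C(=O)OCC[Si](C)(C)C)[C@H](O[Si](C)(C)C(C)(C)C)/C=C/C(C)(C)O[Si](CC)(CC)CC)/C(C)=C/CC/C(C)=C\COC(=O)c1ccccc1 | intermediate
23 | 2-(trimethylsilyl)ethyl (2E,3R,4E)-2-[(3R,4E,8Z)-10-(benzoyloxy)-3-hydroxy-4,8-dimethyldeca-4,8-dien-1-ylidene]-3-(tert-butyldimethylsilyloxy)-6-methyl-6-(triethylsilyloxy)hept-4-enoate | O[C@H](C/C=C(/C(=O)OCC[Si](C)(C)C)[C@H](O[Si](C)(C)C(C)(C)C)/C=C/C(C)(C)O[Si](CC)(CC)CC)/C(C)=C/CC/C(C)=C\COC(=O)c1ccccc1 | intermediate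
24 | (2E,3R,4E)-2-[(3R,4E,8Z)-10-(benzoyloxy)-3-hydroxy-4,8-dimethyldeca-4,8-dien-1-ylidene]-3,6-dihydroxy-6-methylhept-4-enoic acid | O[C@H](C/C=C(/C(=O)O)[C@H](O)/C=C/C(C)(C)O)/C(C)=C/CC/C(C)=C\COC(=O)c1ccccc1 | intermediate
25 | mixed acetic anhydride of 26 | CC(=O)O[C@H](C/C=C(/C(=O)OC(C)=O)[C@H](OC(C)=O)/C=C/C(C)(C)O)/C(C)=C/CC/C(C)=C\COC(=O)c1ccccc1 | intermediate
26 | (2E,3R,4E)-3-acetoxy-2-[(3R,4E,8Z)-3-acetoxy-10-(benzoyloxy)-4,8-dimethyldeca-4,8-dien-1-ylidene]-6-hydroxy-6-methylhept-4-enoic acid | CC(=O)O[C@H](C/C=C(/C(=O)O)[C@H](OC(C)=O)/C=C/C(C)(C)O)/C(C)=C/CC/C(C)=C\COC(=O)c1ccccc1 | intermediate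
27 | 1,1-dimethylallyl cation derived from 26 | CC(=O)O[C@H](C/C=C(/C(=O)O)[C@H](OC(C)=O)/C=C/[C+](C)C)/C(C)=C/CC/C(C)=C\COC(=O)c1ccccc1 | intermediate
28 | (3E,4S,5R)-4-acetoxy-3-[(3R,4E,8Z)-3-acetoxy-10-(benzoyloxy)-4,8-dimethyldeca-4,8-dien-1-ylidene]-5-(2-methylprop-1-en-1-yl)oxolan-2-one | CC(=O)O[C@H](C/C=C1/C(=O)O[C@H](C=C(C)C)[C@H]1OC(C)=O)/C(C)=C/CC/C(C)=C\COC(=O)c1ccccc1 | target

Total step count: 15. Longest linear sequence: 11 steps (4, 5, 7 to 15).

**Steps most likely to fail**

1. Step 15. The allyl cation may lose a proton to give a 1,3-diene, the released water may open the acetoxonium ion with acetyl migration, or the facial selectivity at C5 may be poor. The fallback sets out from 26 and returns at 28, and it avoids a free cation. Catalytic Ph3SiOReO3 in Et2O at −50 to 0 °C moves the hydroxyl group suprafacially through a perrhenate ester ([3,3]-type 1,3-transposition of the allylic alcohol). This gives (2E,3S,4R)-3-acetoxy-2-[(3R,4E,8Z)-3-acetoxy-10-(benzoyloxy)-4,8-dimethyldeca-4,8-dien-1-ylidene]-4-hydroxy-6-methylhept-5-enoic acid F1. This γ-hydroxy acid should lactonise by ordinary acyl substitution at O1–C2, either spontaneously or on contact with pyridinium p-toluenesulfonate. Lactonisation drains the reversible transposition, and the epimer that leads to the less crowded trans lactone 28 should close faster.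

2. Step 12. Addition may be slow because of the branched α-substituent of the dienolate, or catalyst control over the aldehyde face may erode. The fallback sets out from 21 and 4 and returns at 23, and it separates bond formation from stereocontrol. BF3·OEt2 in CH2Cl2 at −78 °C should effect the vinylogous Mukaiyama aldol without facial control, giving 23 together with its epimer 2-(trimethylsilyl)ethyl (2E,3R,4E)-2-[(3S,4E,8Z)-10-(benzoyloxy)-3-hydroxy-4,8-dimethyldeca-4,8-dien-1-ylidene]-3-(tert-butyldimethylsilyloxy)-6-methyl-6-(triethylsilyloxy)hept-4-enoate F2. Buffered Dess–Martin oxidation converts both epimers into 2-(trimethylsilyl)ethyl (2E,3R,4E)-2-[(4E,8Z)-10-(benzoyloxy)-4,8-dimethyl-3-oxodeca-4,8-dien-1-ylidene]-3-(tert-butyldimethylsilyloxy)-6-methyl-6-(triethylsilyloxy)hept-4-enoate F3. A Corey–Bakshi–Shibata reduction with the (S)-methyl-oxazaborolidine and catecholborane in toluene at −78 °C then treats the α-methylalkenyl group as the large substituent and should return 23 with 3'R.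

3. Step 11. The lithium dienolate may expel silyloxide (E1cB) before it is silylated on oxygen. The fallback sets out from 15 and returns at 21, and it keeps the C3 oxygen as an oxide, which cannot leave. LiOH/H2O2 followed by Na2SO3 cleaves the unprotected imide through (2S,3R,4E)-2-ethenyl-3-hydroxy-6-methyl-6-(triethylsilyloxy)hept-4-eneperoxoic acid F4 to (2S,3R,4E)-2-ethenyl-3-hydroxy-6-methyl-6-(triethylsilyloxy)hept-4-enoic acid F5. Steglich esterification (DCC, DMAP, Me3SiCH2CH2OH) then gives 2-(trimethylsilyl)ethyl (2S,3R,4E)-2-ethenyl-3-hydroxy-6-methyl-6-(triethylsilyloxy)hept-4-enoate F6. Two equivalents of LiN(iPr)2 at −78 °C form the dilithium alkoxide dienolate of this ester F7, and excess t-BuMe2SiCl with DMPU silylates both oxygen atoms to give 21.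

**Further compounds**
F1 | step 15 | (2E,3S,4R)-3-acetoxy-2-[(3R,4E,8Z)-3-acetoxy-10-(benzoyloxy)-4,8-dimethyldeca-4,8-dien-1-ylidene]-4-hydroxy-6-methylhept-5-enoic acid | CC(=O)O[C@H](C/C=C(/C(=O)O)[C@H](OC(C)=O)[C@H](O)C=C(C)C)/C(C)=C/CC/C(C)=C\COC(=O)c1ccccc1
F2 | step 12 | 2-(trimethylsilyl)ethyl (2E,3R,4E)-2-[(3S,4E,8Z)-10-(benzoyloxy)-3-hydroxy-4,8-dimethyldeca-4,8-dien-1-ylidene]-3-(tert-butyldimethylsilyloxy)-6-methyl-6-(triethylsilyloxy)hept-4-enoate | O[C@@H](C/C=C(/C(=O)OCC[Si](C)(C)C)[C@H](O[Si](C)(C)C(C)(C)C)/C=C/C(C)(C)O[Si](CC)(CC)CC)/C(C)=C/CC/C(C)=C\COC(=O)c1ccccc1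
F3 | step 12 | 2-(trimethylsilyl)ethyl (2E,3R,4E)-2-[(4E,8Z)-10-(benzoyloxy)-4,8-dimethyl-3-oxodeca-4,8-dien-1-ylidene]-3-(tert-butyldimethylsilyloxy)-6-methyl-6-(triethylsilyloxy)hept-4-enoate | O=C(C/C=C(/C(=O)OCC[Si](C)(C)C)[C@H](O[Si](C)(C)C(C)(C)C)/C=C/C(C)(C)O[Si](CC)(CC)CC)/C(C)=C/CC/C(C)=C\COC(=O)c1ccccc1
F4 | step 11 | (2S,3R,4E)-2-ethenyl-3-hydroxy-6-methyl-6-(triethylsilyloxy)hept-4-eneperoxoic acid | OOC(=O)[C@@H](C=C)[C@H](O)/C=C/C(C)(C)O[Si](CC)(CC)CC
F5 | step 11 | (2S,3R,4E)-2-ethenyl-3-hydroxy-6-methyl-6-(triethylsilyloxy)hept-4-enoic acid | OC(=O)[C@@H](C=C)[C@H](O)/C=C/C(C)(C)O[Si](CC)(CC)CC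
F6 | step 11 | 2-(trimethylsilyl)ethyl (2S,3R,4E)-2-ethenyl-3-hydroxy-6-methyl-6-(triethylsilyloxy)hept-4-enoate | C[Si](C)(C)CCOC(=O)[C@@H](C=C)[C@H](O)/C=C/C(C)(C)O[Si](CC)(CC)CC
F7 | step 11 | dilithium alkoxide dienolate of F6 | [Li]OC(OCC[Si](C)(C)C)=C(C=C)[C@H](O[Li])/C=C/C(C)(C)O[Si](CC)(CC)CC
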